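**Remark on the chemistry (assumption):** the sense of induction of the nickel/chiral phosphine catalyst in step 6 cannot be predicted with confidence. It is assumed that the ligand antipode that delivers (R)-13 is identified in a first trial; both antipodes are accessible. Ring atoms carry the target numbering throughout: C1 ketone, C2 heptenyl-bearing, C3 hydroxymethyl-bearing, C4 carbinol, C5 epoxide CH, C6 quaternary epoxide carbon.

## Structural features

The target is one six-membered carbocycle, a cyclohex-2-enone, cis-fused to an oxirane across C5–C6. C1 is the ketone, C2 carries an (E)-hept-1-enyl group, C3 a hydroxymethyl group, C4 a secondary hydroxyl, and the quaternary epoxide carbon C6 an (E)-2-methylbut-2-enoic acid chain attached through CH2. C4, C5 and C6 are three contiguous stereocentres, all R; the C4 hydroxyl lies on the face of the epoxide oxygen and the acid chain on the opposite face. The C2=C3 bond is tetrasubstituted and forms a dienone with the heptenyl alkene, whose chain carries an activated allylic CH2 group. Fragile elements are the α,β-epoxy ketone (base, nucleophiles), the γ-hydroxy enone and the dienyl unit; any precursor with an enolisable C5 and an oxygen leaving group on C6 can aromatise by β-elimination. The difficulty is twofold: the oxygenated quaternary centre C6 must be made in one absolute configuration and relayed to C5 and C4, and the ring carries oxygen at C1 and C4 in two different oxidation states. The key step exploits the C2=C3 alkene, flanked by C1 and C4, with quaternary C6 across the ring: this is an alkyne (C2, C3) inserted into one C(O)–CH2 bond of a 3,3-disubstituted cyclobutanone whose carbonyl carbon becomes C4, whose C3 becomes C6 and whose enantiotopic CH2 groups become C1 and C5.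

## Logic of the disconnections

22 is traced to 21 by exchanging the acid O–H for an O–CH3 bond. A free acid would interfere with the olefination, the fluoride step and the borohydride step. The demand is an ester cleavage at the end that spares the epoxy ketone.

21 is traced to 20 by removing the C4–H bond (carbinol to ketone). C4 can then be set last, from the two stereocentres already present. The forward reduction must choose C4 over C1 and the face anti to the epoxide; the free hydroxymethyl group on C3 is kept unprotected at this point so that it can deliver the hydride.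

20 is traced to 19 by cutting the C5–O bond of the oxirane and re-silylating both oxygens. The epoxide oxygen is then the C6 oxygen installed by the key step, so its configuration is inherited. The forward step needs a leaving group on C5 anti to that oxygen. A fluoride-labile alkylsilyl group is chosen on the primary oxygen, in place of a robust arylsilyl group, so that one fluoride treatment frees the nucleophile and the directing hydroxyl together and a separate desilylation is saved.

19 is traced through 18 to 17 by cutting C5–Br. C5 holds the only α-hydrogens of either ketone, so regiochemistry is not an issue; the demand is facial selectivity next to quaternary C6.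

17 is traced to 16 by cutting the side-chain C=C bond (Wittig olefination, E-selective). This cut is placed before the epoxide is made: the aldehyde would otherwise be a β,γ-epoxy aldehyde, prone to ring-opening elimination. The forward step must take the aldehyde in the presence of two ketones.

16 is traced to 15 by re-forming the two C–O bonds of the dimethyl acetal. The acetal is inert to nickel and to the radical oxidation; the demand is a hydrolysis mild enough for both silyl ethers.

15 is traced to 13 by removing the C1 carbonyl oxygen. The key step can only deliver C1 as CH2, and C1 is allylic and γ to the C4 carbonyl. The oxidation is placed before the epoxide (a radical at C1 next to an oxirane would open it) and before the enoate (one more allylic CH2). The demand is site selectivity against the allylic CH2 of the heptenyl chain.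

13 is traced to 7 and 12 by cutting C3–C4 and C1–C2. This removes the ring, the tetrasubstituted alkene and the only stereocentre in one operation and leaves two achiral pieces. The demands are alkyne orientation, choice between two enantiotopic C–C bonds, and C–C cleavage in preference to loss of the silyloxy group. The (R) configuration at the carbinol carbon of 13 is the one that maps onto (R)-C6 of 22 (oxygen on the later epoxide face).

7 is traced to 6 by restoring two C–Cl bonds, and 6 to 3 and 4 (through 5) by cutting the C(O)–CH2 and CCl2–C(O–Si) ring bonds ([2+2] cycloaddition). The forward steps must tolerate an acetal and a tertiary silyl ether, so Lewis acid and protic acid are kept away.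

3 is traced to 1 by cutting the O–Si bond; the demand is kinetic enolisation at the methyl group.

12 is traced to 10 and 11 by cutting the C(sp)–C(sp2) bond (Sonogashira coupling); 11 is a catalogue compound, which saves a silylation. 10 is traced to 8 by cutting C–I (hydrometalation/iodination), which must deliver the (E) isomer only.

## Other disconnections considered

**Alternative 1:** The bond cut is C5–O of the oxirane, traced to an isomeric epoxy alcohol A2 whose oxirane spans C6–C1 and whose C5 hydroxyl lies on the other face. The cis C4/C5 dioxygen pattern of A2 would be set by enzymatic cis-dihydroxylation of an aromatic ring. In the forward key step base forms the C5 alkoxide, which attacks C6 from the side opposite the C6–O bond (Payne rearrangement). This should give A1, with the epoxide on C5–C6 cis to the C4 ether and a C1 alkoxide for later oxidation to the ketone.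
- In its favour: the absolute configuration comes from an enzyme, the epoxide/C4 relationship follows stereospecifically from an invertive step, and C1 is oxygenated from the start. On these points (no ligand screening, no C–H oxidation at C1, no regioselective reduction of a dione) it is better than the chosen plan, and in stereochemical reliability at C4–C6 at least its equal.
- Against it here: the Payne step is an equilibrium between a vinyl epoxide and an allylic alcohol whose position is not assured, and the alkoxide of A2 could also open the vinyl epoxide in the SN2' sense. A1 still lacks most of the carbon skeleton: the heptenyl group must be joined to C2, the allyl group extended to the methylbutenoate and the ester reduced. Building the allyl-bearing quaternary C6 into A2 is itself a multistep task.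
- Comparison: both plans close the epoxide by intramolecular SN2 displacement. Alternative 1 starts from the ring and adds carbon; the chosen plan makes ring, C2=C3 alkene and C6 together from two achiral pieces and should be shorter overall.

**Alternative 2:** The cut is the ring double bond C2=C3. Forward, the ruthenium alkylidene of the second-generation Grubbs catalyst, under ethylene, would engage the terminal alkyne and the 1,1-disubstituted alkene of open-chain epoxy enyne A4 (ring-closing enyne metathesis). This closes the carbocycle and leaves diene A3 with a vinyl group on C2.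
- In its favour: the epoxide, the C4 oxygen and the C1 oxygen are in place and stereodefined before the ring exists. What follows is cross-metathesis of the vinyl group with a terminal olefin, oxidation of the C1 alcohol and deprotection. There is no allylic C–H oxidation, no halogenation next to a quaternary centre and no regioselective ketone reduction; in this endgame it is better than the chosen plan.
- Against it: A4 holds four contiguous stereocentres, one a fully substituted epoxide carbon, to be assembled by acyclic asymmetric synthesis. The metathesis must form a tetrasubstituted ring alkene from a hindered olefin next to a free propargylic alcohol and an epoxide, where catalyst chelation or slow turnover would be the concern.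
- Comparison: both plans create the C2=C3 alkene in the ring-forming step. Metathesis creates no stereocentre, whereas the nickel annulation creates C6 under catalyst control. The chosen plan reaches its two key partners in five steps from simple materials, which Alternative 2 could not match; after the key step the two are about equal, or Alternative 2 slightly shorter.

**Alternative 3:** Three ring bonds are cut at once: C4–C5, C6–C1 and C1–C2. Forward, chromium carbene complex A6 (a dienyl(methoxy)carbene on a Cr(CO)5 fragment), enyne ester A7 and one carbonyl ligand would combine on heating (Dötz benzannulation) to phenol A5. The carbene carbon becomes C4 (methyl ether), the carbonyl ligand C1 (free phenol) and the alkyne carbons C5 and C6.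
- In its favour: it is the most convergent of the four plans. Every carbon substituent sits on the right ring atom with the usual regiochemistry of terminal alkynes, and C1 and C4 emerge oxygenated and differentiated. In convergence and in the C1/C4 oxidation pattern it is better than the chosen plan.
- Against it: A5 is a flat arene, so none of the three stereocentres exists after the key step. The route would depend on oxidative dearomatisation, an enantioselective nucleophilic epoxidation of C5=C6 in the presence of the dienyl and enoate groups, and a face-selective C4 reduction. Chromium is stoichiometric, and the dienyl carbene complex and the skipped enyne A7 (prone to base-induced isomerisation) are delicate partners.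
- Comparison: Alternative 3 postpones all stereochemistry to a reagent-controlled epoxidation, whereas the chosen plan fixes C6 in the ring-forming event and relays it to C5 intramolecularly. The oxidation-state problem that costs the chosen plan two uncertain steps is absent; step counts should be comparable.

Key step: step 6

## Route

**Step 1**
Reactants: 1 4,4-dimethoxybutan-2-one
Product: 3 triethyl[(4,4-dimethoxybut-1-en-2-yl)oxy]silane, via lithium 4,4-dimethoxybut-1-en-2-olate 2 (not isolated)
Conditions: LiN(i-Pr)2, THF, −78 °C; then Et3SiCl, −78 °C to 0 °C
Reagents that add atoms: chlorotriethylsilane, CC[Si](Cl)(CC)CC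
Why: Kinetic deprotonation by the hindered amide at −78 °C takes place at the methyl group, not at the CH2 group whose enolate could expel methoxide, and O-silylation of the lithium enolate gives the less substituted silyl enol ether (kinetic silyl enol ether formation). No stereocentre is formed.

**Step 2**
Reactants: 3 triethyl[(4,4-dimethoxybut-1-en-2-yl)oxy]silane; 4 trichloroacetyl chloride
Product: 6 2,2-dichloro-3-(2,2-dimethoxyethyl)-3-(triethylsilyloxy)cyclobutan-1-one (racemic), via dichloroketene 5 (not isolated)
Conditions: Zn–Cu couple, Et2O/DME, 0 °C to rt, slow addition of 4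
Reagents that add atoms: none
Why: Zinc dechlorinates 4 to dichloroketene, which undergoes the thermal [2+2] cycloaddition typical of ketenes with electron-rich alkenes; the nucleophilic CH2 terminus of 3 bonds to the ketene carbonyl carbon, so the silyloxy-bearing carbon ends at the 3-position. DME ties up the ZnCl2 formed, which protects the acetal and the enol ether; the single stereocentre of 6 is racemic and disappears in step 3.

**Step 3**
Reactants: 6 2,2-dichloro-3-(2,2-dimethoxyethyl)-3-(triethylsilyloxy)cyclobutan-1-one
Product: 7 3-(2,2-dimethoxyethyl)-3-(triethylsilyloxy)cyclobutan-1-one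
Conditions: Zn dust, NH4Cl, MeOH, 0 °C to rt
Reagents that add atoms: none
Why: Zinc reduces the two C–Cl bonds α to the carbonyl (reductive dehalogenation through the zinc enolate); buffering with NH4Cl in methanol avoids acetic acid, and methanol is degenerate toward the dimethyl acetal. The product is achiral, with a mirror plane through the carbonyl carbon and C3.

**Step 4**
Reactants: 8 hept-1-yne
Product: 10 (E)-1-iodohept-1-ene, via (E)-hept-1-enylzirconocene chloride 9 (not isolated)
Conditions: Cp2Zr(H)Cl, THF, rt; then I2, 0 °C
Reagents that add atoms: iodine, II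
Why: Hydrozirconation adds Zr–H syn across the terminal alkyne with zirconium on the terminal carbon, and iodinolysis of the C–Zr bond proceeds with retention, which fixes the (E) geometry.

**Step 5**
Reactants: 10 (E)-1-iodohept-1-ene; 11 tert-butyldimethyl(prop-2-yn-1-yloxy)silane
Product: 12 tert-butyl{[(E)-dec-4-en-2-yn-1-yl]oxy}dimethylsilane
Conditions: Pd(PPh3)2Cl2 (2 mol %), CuI (4 mol %), Et3N, THF, rt
Reagents that add atoms: none
Why: Sonogashira coupling of a vinyl iodide with a terminal alkyne under palladium/copper catalysis at room temperature; the (E) geometry is retained and the silyl ether is inert.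

**Step 6**
Reactants: 7 3-(2,2-dimethoxyethyl)-3-(triethylsilyloxy)cyclobutan-1-one; 12 tert-butyl{[(E)-dec-4-en-2-yn-1-yl]oxy}dimethylsilane
Product: 13 (5R)-2-{[tert-butyl(dimethyl)silyl]oxymethyl}-5-(2,2-dimethoxyethyl)-3-[(E)-hept-1-enyl]-5-(triethylsilyloxy)cyclohex-2-en-1-one
Conditions: Ni(cod)2 (10 mol %), neomenthyldiphenylphosphine (one antipode, 20 mol %), toluene, 90 °C, slow addition of 12
Reagents that add atoms: none
Why: Zerovalent nickel binds the alkyne of 12 and the carbonyl of 7 and couples them by oxidative cyclisation to a spiro oxanickelacyclopentene in which the carbonyl carbon (C4) is bonded to the alkyne carbon carrying CH2OTBS (C3) and nickel sits on the alkenyl-substituted carbon (C2), where the conjugated double bond can stabilise it in an η3 fashion; this is the required regiochemistry and the heptenyl group secures it. β-Carbon elimination then opens the strained four-membered ring to a seven-membered divalent nickelacycle, and C(sp3)–C(sp2) reductive elimination forms C1–C2, returns zerovalent nickel and closes the six-membered ring, so the ring arises by formal insertion of the alkyne into one C(O)–CH2 bond (a [4+2] annulation closed by reductive elimination from the seven-membered metallacycle, not by a polar cyclisation). The closest known reaction type is the zerovalent-nickel-catalysed [4+2] annulation of 3,3-disubstituted cyclobutanones with internal alkynes, a reaction family in which ligand-controlled desymmetrisation of the prochiral ketone is established; the silyloxy group at the 3-position and the enyne partner are new spectators on that template. The single new stereocentre, C6, is fixed when one of the two enantiotopic C(O)–CH2 bonds is chosen in the β-carbon elimination, under control of the chiral phosphine on nickel (catalyst control). The step needs three selectivities: alkyne orientation (alkenyl effect), enantiotopic bond choice (ligand) and C–C cleavage followed by reductive elimination in preference to β-silyloxy elimination from the Ni–CH2–C(OSiEt3) unit; the absence of β-hydrogens at the quaternary carbon, the poor leaving ability of a trialkylsilyloxy group and the strain released on C–C cleavage favour the desired path. Slow addition of 12 limits enyne oligomerisation.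

**Step 7**
Reactants: 13 (5R)-2-{[tert-butyl(dimethyl)silyl]oxymethyl}-5-(2,2-dimethoxyethyl)-3-[(E)-hept-1-enyl]-5-(triethylsilyloxy)cyclohex-2-en-1-one
Product: 15 (5R)-2-{[tert-butyl(dimethyl)silyl]oxymethyl}-5-(2,2-dimethoxyethyl)-3-[(E)-hept-1-enyl]-5-(triethylsilyloxy)cyclohex-2-ene-1,4-dione, via C1 tert-butyl peroxide 14 (not isolated)
Conditions: Rh2(cap)4 (dirhodium tetracaprolactamate, 1 mol %), t-BuOOH (70% aq., 5 equiv), ClCH2CH2Cl, 40 °C
Reagents that add atoms: tert-butyl hydroperoxide, CC(C)(C)OO
Why: Catalytic allylic oxidation of an enone to an ene-1,4-dione by the tert-butylperoxy radical chain: the C1–H bonds are the only ring C–H bonds that are allylic and γ to the C4 carbonyl, abstraction gives a radical delocalised over C1–C2–C3 toward the carbonyl, capture gives peroxide 14 and loss of tert-butanol gives the ketone. Quaternary C6 is not touched, and the oxidation is done before any epoxide or enoate is present.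

**Step 8**
Reactants: 15 (5R)-2-{[tert-butyl(dimethyl)silyl]oxymethyl}-5-(2,2-dimethoxyethyl)-3-[(E)-hept-1-enyl]-5-(triethylsilyloxy)cyclohex-2-ene-1,4-dione
Product: 16 2-[(1R)-4-{[tert-butyl(dimethyl)silyl]oxymethyl}-3-[(E)-hept-1-enyl]-2,5-dioxo-1-(triethylsilyloxy)cyclohex-3-en-1-yl]acetaldehyde
Conditions: pyridinium p-toluenesulfonate (0.2 equiv), acetone/H2O (9:1), 40 °C
Reagents that add atoms: water, O
Why: Mild acid-catalysed hydrolysis of the dimethyl acetal; the tertiary triethylsilyl ether and the primary TBS ether should survive this weak acid. The aldehyde is released while C6 still carries a silyl ether, so no β,γ-epoxy aldehyde is ever formed.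

**Step 9**
Reactants: 16 2-[(1R)-4-{[tert-butyl(dimethyl)silyl]oxymethyl}-3-[(E)-hept-1-enyl]-2,5-dioxo-1-(triethylsilyloxy)cyclohex-3-en-1-yl]acetaldehyde
Product: 17 methyl (2E)-4-[(1R)-4-{[tert-butyl(dimethyl)silyl]oxymethyl}-3-[(E)-hept-1-enyl]-2,5-dioxo-1-(triethylsilyloxy)cyclohex-3-en-1-yl]-2-methylbut-2-enoate
Conditions: Ph3P=C(CH3)CO2CH3 (1.5 equiv), CH2Cl2, rt
Reagents that add atoms: methyl 2-(triphenyl-λ5-phosphanylidene)propanoate, COC(=O)C(C)=P(c1ccccc1)(c1ccccc1)c1ccccc1
Why: Wittig olefination with a stabilised α-methyl ylide, which reacts with the aldehyde only (both ketones are hindered and much less electrophilic) and gives the (E)-trisubstituted enoate, as is general for stabilised ylides.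

**Step 10**
Reactants: 17 methyl (2E)-4-[(1R)-4-{[tert-butyl(dimethyl)silyl]oxymethyl}-3-[(E)-hept-1-enyl]-2,5-dioxo-1-(triethylsilyloxy)cyclohex-3-en-1-yl]-2-methylbut-2-enoate
Product: 19 methyl (2E)-4-[(1S,6R)-6-bromo-4-{[tert-butyl(dimethyl)silyl]oxymethyl}-3-[(E)-hept-1-enyl]-2,5-dioxo-1-(triethylsilyloxy)cyclohex-3-en-1-yl]-2-methylbut-2-enoate, via trimethylsilyl enol ether 18 (not isolated)
Conditions: Me3SiOTf (1.1 equiv), Et3N (1.3 equiv), CH2Cl2, −78 to −20 °C; then N-bromosuccinimide, −78 °C
Reagents that add atoms: N-bromosuccinimide, O=C1CCC(=O)N1Br
Why: Soft enolisation can only give enol ether 18, because C5 carries the only α-hydrogens of either ketone, and it avoids a free enolate that could expel the β-silyloxy group; electrophilic bromination of the silyl enol ether then places bromine on C5. The C5 stereocentre is set by the facial preference next to quaternary C6: approach anti to the Et3SiO group, whose silyl umbrella shields its face, should place bromine trans to that oxygen, as the next step requires.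

**Step 11**
Reactants: 19 methyl (2E)-4-[(1S,6R)-6-bromo-4-{[tert-butyl(dimethyl)silyl]oxymethyl}-3-[(E)-hept-1-enyl]-2,5-dioxo-1-(triethylsilyloxy)cyclohex-3-en-1-yl]-2-methylbut-2-enoate
Product: 20 methyl (2E)-4-[(1R,6S)-3-[(E)-hept-1-enyl]-4-(hydroxymethyl)-2,5-dioxo-7-oxabicyclo[4.1.0]hept-3-en-1-yl]-2-methylbut-2-enoate
Conditions: Bu4NF (2.5 equiv), THF, −20 to 0 °C
Reagents that add atoms: none
Why: Fluoride cleaves both silyl ethers; the tertiary C6 alkoxide, anti to the C5–Br bond, displaces bromide intramolecularly (SN2, 3-exo-tet, halohydrin-type epoxide closure), so the epoxide oxygen stays on the face fixed in step 6 and C5 is inverted to the required configuration. The primary hydroxyl freed at the same time is the directing group for step 12; the methyl ester should survive the short exposure.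

**Step 12**
Reactants: 20 methyl (2E)-4-[(1R,6S)-3-[(E)-hept-1-enyl]-4-(hydroxymethyl)-2,5-dioxo-7-oxabicyclo[4.1.0]hept-3-en-1-yl]-2-methylbut-2-enoate
Product: 21 methyl (2E)-4-[(1R,5R,6R)-3-[(E)-hept-1-enyl]-5-hydroxy-4-(hydroxymethyl)-2-oxo-7-oxabicyclo[4.1.0]hept-3-en-1-yl]-2-methylbut-2-enoate
Conditions: Me4NBH(OAc)3 (3 equiv), MeCN/AcOH (2:1), −30 °C
Reagents that add atoms: none
Why: Hydroxyl-directed reduction (Saksena–Evans type): the C3 hydroxymethyl group exchanges onto boron and delivers hydride through a six-membered transition state to the neighbouring C4 carbonyl, while the triacetoxyborohydride attacks the remote C1 ketone only slowly and the enoate not at all, which sets the regiochemistry. Hydride should add to C4 anti to the adjacent epoxide C–O bond (Felkin–Anh-type preference), giving the C4 hydroxyl cis to the epoxide, (R) at C4.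

**Step 13**
Reactants: 21 methyl (2E)-4-[(1R,5R,6R)-3-[(E)-hept-1-enyl]-5-hydroxy-4-(hydroxymethyl)-2-oxo-7-oxabicyclo[4.1.0]hept-3-en-1-yl]-2-methylbut-2-enoate
Product: 22 (2E)-4-[(1R,5R,6R)-3-[(E)-hept-1-enyl]-5-hydroxy-4-(hydroxymethyl)-2-oxo-7-oxabicyclo[4.1.0]hept-3-en-1-yl]-2-methylbut-2-enoic acid
Conditions: Me3SnOH (5 equiv), ClCH2CH2Cl, 70 °C; then dilute aq. KHSO4
Reagents that add atoms: trimethyltin hydroxide, C[Sn](C)(C)O
Why: Tin-hydroxide-mediated ester cleavage, a near-neutral acyl substitution that is generally compatible with epoxides, allylic alcohols and enones; the stannyl ester is protonated on mildly acidic work-up. No stereocentre is involved.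

## Compound list

1 | 4,4-dimethoxybutan-2-one | CC(=O)CC(OC)OC | starting material
2 | lithium 4,4-dimethoxybut-1-en-2-olate | [Li]OC(=C)CC(OC)OC | intermediate
3 | triethyl[(4,4-dimethoxybut-1-en-2-yl)oxy]silane | C=C(O[Si](CC)(CC)CC)CC(OC)OC | intermediate
4 | trichloroacetyl chloride | O=C(Cl)C(Cl)(Cl)Cl | starting material
5 | dichloroketene | O=C=C(Cl)Cl | intermediate
6 | 2,2-dichloro-3-(2,2-dimethoxyethyl)-3-(triethylsilyloxy)cyclobutan-1-one (racemic) | O=C1CC(CC(OC)OC)(O[Si](CC)(CC)CC)C1(Cl)Cl | intermediate
7 | 3-(2,2-dimethoxyethyl)-3-(triethylsilyloxy)cyclobutan-1-one | O=C1CC(CC(OC)OC)(O[Si](CC)(CC)CC)C1 | intermediate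
8 | hept-1-yne | CCCCCC#C | starting material
9 | chlorobis(cyclopentadienyl)[(E)-hept-1-enyl]zirconium | CCCCC/C=C/[Zr](Cl)(C1C=CC=C1)C1C=CC=C1 | intermediate
10 | (E)-1-iodohept-1-ene | CCCCC/C=C/I | intermediate
11 | tert-butyldimethyl(prop-2-yn-1-yloxy)silane | C#CCO[Si](C)(C)C(C)(C)C | starting material
12 | tert-butyl{[(E)-dec-4-en-2-yn-1-yl]oxy}dimethylsilane | CCCCC/C=C/C#CCO[Si](C)(C)C(C)(C)C | intermediate
13 | (5R)-2-{[tert-butyl(dimethyl)silyl]oxymethyl}-5-(2,2-dimethoxyethyl)-3-[(E)-hept-1-enyl]-5-(triethylsilyloxy)cyclohex-2-en-1-one | CCCCC/C=C/C1=C(CO[Si](C)(C)C(C)(C)C)C(=O)C[C@](O[Si](CC)(CC)CC)(CC(OC)OC)C1 | intermediate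
14 | (5R)-4-(tert-butylperoxy)-2-{[tert-butyl(dimethyl)silyl]oxymethyl}-5-(2,2-dimethoxyethyl)-3-[(E)-hept-1-enyl]-5-(triethylsilyloxy)cyclohex-2-en-1-one (both epimers at the peroxy carbon) | CCCCC/C=C/C1=C(CO[Si](C)(C)C(C)(C)C)C(=O)C[C@](O[Si](CC)(CC)CC)(CC(OC)OC)C1OOC(C)(C)C | intermediate
15 | (5R)-2-{[tert-butyl(dimethyl)silyl]oxymethyl}-5-(2,2-dimethoxyethyl)-3-[(E)-hept-1-enyl]-5-(triethylsilyloxy)cyclohex-2-ene-1,4-dione | CCCCC/C=C/C1=C(CO[Si](C)(C)C(C)(C)C)C(=O)C[C@](O[Si](CC)(CC)CC)(CC(OC)OC)C1=O | intermediate
16 | 2-[(1R)-4-{[tert-butyl(dimethyl)silyl]oxymethyl}-3-[(E)-hept-1-enyl]-2,5-dioxo-1-(triethylsilyloxy)cyclohex-3-en-1-yl]acetaldehyde | CCCCC/C=C/C1=C(CO[Si](C)(C)C(C)(C)C)C(=O)C[C@](O[Si](CC)(CC)CC)(CC=O)C1=O | intermediate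
17 | methyl (2E)-4-[(1R)-4-{[tert-butyl(dimethyl)silyl]oxymethyl}-3-[(E)-hept-1-enyl]-2,5-dioxo-1-(triethylsilyloxy)cyclohex-3-en-1-yl]-2-methylbut-2-enoate | CCCCC/C=C/C1=C(CO[Si](C)(C)C(C)(C)C)C(=O)C[C@](O[Si](CC)(CC)CC)(C/C=C(\C)C(=O)OC)C1=O | intermediate
18 | methyl (2E)-4-[(1R)-4-{[tert-butyl(dimethyl)silyl]oxymethyl}-3-[(E)-hept-1-enyl]-2-oxo-1-(triethylsilyloxy)-5-(trimethylsilyloxy)cyclohexa-3,5-dien-1-yl]-2-methylbut-2-enoate | CCCCC/C=C/C1=C(CO[Si](C)(C)C(C)(C)C)C(O[Si](C)(C)C)=C[C@](O[Si](CC)(CC)CC)(C/C=C(\C)C(=O)OC)C1=O | intermediate
19 | methyl (2E)-4-[(1S,6R)-6-bromo-4-{[tert-butyl(dimethyl)silyl]oxymethyl}-3-[(E)-hept-1-enyl]-2,5-dioxo-1-(triethylsilyloxy)cyclohex-3-en-1-yl]-2-methylbut-2-enoate (bromine trans to the silyloxy group) | CCCCC/C=C/C1=C(CO[Si](C)(C)C(C)(C)C)C(=O)[C@H](Br)[C@](O[Si](CC)(CC)CC)(C/C=C(\C)C(=O)OC)C1=O | intermediate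
20 | methyl (2E)-4-[(1R,6S)-3-[(E)-hept-1-enyl]-4-(hydroxymethyl)-2,5-dioxo-7-oxabicyclo[4.1.0]hept-3-en-1-yl]-2-methylbut-2-enoate | CCCCC/C=C/C1=C(CO)C(=O)[C@H]2O[C@@]2(C/C=C(\C)C(=O)OC)C1=O | intermediate
21 | methyl (2E)-4-[(1R,5R,6R)-3-[(E)-hept-1-enyl]-5-hydroxy-4-(hydroxymethyl)-2-oxo-7-oxabicyclo[4.1.0]hept-3-en-1-yl]-2-methylbut-2-enoate | CCCCC/C=C/C1=C(CO)[C@@H](O)[C@H]2O[C@@]2(C/C=C(\C)C(=O)OC)C1=O | intermediate
22 | (2E)-4-[(1R,5R,6R)-3-[(E)-hept-1-enyl]-5-hydroxy-4-(hydroxymethyl)-2-oxo-7-oxabicyclo[4.1.0]hept-3-en-1-yl]-2-methylbut-2-enoic acid (CNP0332048.1) | CCCCC/C=C/C1=C(CO)[C@@H](O)[C@H]2O[C@@]2(C/C=C(\C)C(=O)O)C1=O | target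

## Step count and least certain steps

Total: 13 steps. Longest linear sequence: 11 steps (steps 1, 2, 3, then 6 to 13, from 1 to 22); the enyne branch (steps 4 and 5) joins at step 6.

**Step 6 (key step).** The most likely failure is insufficient discrimination between the two enantiotopic C(O)–CH2 bonds, because the ligand must sense a difference between a silyloxy and an alkyl group two atoms away from nickel. β-Silyloxy elimination from the nickelacycle and nickel-mediated oligomerisation of the enyne are further loss channels. Fallback: give up catalyst control of C6. The same annulation of 7 and 12 with Ni(cod)2 and tricyclohexylphosphine, the best-precedented achiral ligand, would give racemic cyclohexenone F1, which is resolved by preparative chromatography on a chiral stationary phase; the (R) enantiomer re-enters the route as 13.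

**Step 7.** Hydrogen abstraction at the wrong site is the main danger. The allylic CH2 of the heptenyl chain gives a radical delocalised through the whole dienone and is less hindered than C1, so chain oxidation may compete with or exceed ring oxidation; the CH2OTBS hydrogens are a lesser concern. Fallback: remove the competitor instead of tuning the oxidant. Starting from 7 and 11, Sonogashira coupling of 11 with vinyl bromide would give vinyl enyne F2, and the nickel annulation of step 6 with 7 would give vinyl enone F3, in which C1 is the only allylic ring or chain CH2. The oxidation of step 7 then gives vinyl enedione F4, and cross-metathesis of F4 with hept-1-ene (second-generation Hoveyda–Grubbs catalyst, CH2Cl2, 40 °C) builds the (E)-heptenyl group and returns to the route at 15.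

**Step 10.** Poor or reversed facial selectivity in the attack on enol ether 18 is possible. The oxygen on C6 is locally smaller than the CH2 group and the C–C bond is the better hyperconjugative donor, so delivery of bromine cis to the silyloxy group is conceivable; a cis bromide cannot close to the epoxide. Ionisation or elimination of the β-silyloxy group with aromatisation is a second risk. Fallback: invert the stereochemical logic. From 18, PhI(OH)OTs would give α-tosyloxy ketone F5: the enol ether attacks trivalent iodine on the preferred face and tosylate then displaces the iodanyl group with inversion, so the sulfonate ends on the face opposite to the first attack, trans to the silyloxy group. Treatment of F5 with Bu4NF as in step 11 closes the epoxide and returns to the route at 20.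

**Step 11.** Base-induced processes may outrun ring closure: enolisation at C5 with expulsion of the silyloxy group (aromatisation), retro-aldol cleavage of the C5–C6 bond from the C6 alkoxide (which would also erode the configuration of C6 on re-closure), or slow loss of the primary silyl group with prolonged exposure of the epoxy enedione to basic fluoride. Fallback: separate desilylation from ring closure and avoid a basic medium. From 19, aqueous HF in MeCN at 0 °C would remove both silyl groups to give bromohydrin diol F6, and Ag2O in CH2Cl2 (silver-assisted departure of bromide) would close the epoxide and return to the route at 20.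

**Step 12.** Hydride delivery to the wrong face of C4 (hydroxyl trans to the epoxide) is possible if the tethered borohydride prefers the face syn to the epoxide oxygen, away from the C6 side chain. Intermolecular reduction of the activated C1 carbonyl would spoil the regiochemistry. Fallback: replace substrate-directed delivery by catalyst control. From 20, a Corey–Bakshi–Shibata reduction with the oxazaborolidine antipode matched to the (R) carbinol and catecholborane at −78 °C should select the more accessible C4 carbonyl and its face under reagent control and return to the route at 21; no new compound is involved.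

## Further compounds

F1 | step 6 | 2-{[tert-butyl(dimethyl)silyl]oxymethyl}-5-(2,2-dimethoxyethyl)-3-[(E)-hept-1-enyl]-5-(triethylsilyloxy)cyclohex-2-en-1-one (racemic) | CCCCC/C=C/C1=C(CO[Si](C)(C)C(C)(C)C)C(=O)CC(O[Si](CC)(CC)CC)(CC(OC)OC)C1
F2 | step 7 | tert-butyldimethyl(pent-4-en-2-yn-1-yloxy)silane | C=CC#CCO[Si](C)(C)C(C)(C)C
F3 | step 7 | (5R)-2-{[tert-butyl(dimethyl)silyl]oxymethyl}-5-(2,2-dimethoxyethyl)-3-ethenyl-5-(triethylsilyloxy)cyclohex-2-en-1-one | C=CC1=C(CO[Si](C)(C)C(C)(C)C)C(=O)C[C@](O[Si](CC)(CC)CC)(CC(OC)OC)C1
F4 | step 7 | (5R)-2-{[tert-butyl(dimethyl)silyl]oxymethyl}-5-(2,2-dimethoxyethyl)-3-ethenyl-5-(triethylsilyloxy)cyclohex-2-ene-1,4-dione | C=CC1=C(CO[Si](C)(C)C(C)(C)C)C(=O)C[C@](O[Si](CC)(CC)CC)(CC(OC)OC)C1=O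
F5 | step 10 | methyl (2E)-4-[(1R,6R)-4-{[tert-butyl(dimethyl)silyl]oxymethyl}-3-[(E)-hept-1-enyl]-6-[(4-methylphenyl)sulfonyloxy]-2,5-dioxo-1-(triethylsilyloxy)cyclohex-3-en-1-yl]-2-methylbut-2-enoate (sulfonate trans to the silyloxy group) | CCCCC/C=C/C1=C(CO[Si](C)(C)C(C)(C)C)C(=O)[C@H](OS(=O)(=O)c2ccc(C)cc2)[C@](O[Si](CC)(CC)CC)(C/C=C(\C)C(=O)OC)C1=O
F6 | step 11 | methyl (2E)-4-[(1S,6R)-6-bromo-3-[(E)-hept-1-enyl]-1-hydroxy-4-(hydroxymethyl)-2,5-dioxocyclohex-3-en-1-yl]-2-methylbut-2-enoate | CCCCC/C=C/C1=C(CO)C(=O)[C@H](Br)[C@](O)(C/C=C(\C)C(=O)OC)C1=O
F0 | step 12 | none | none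
A1 | alternative 1 | methyl 6-allyl-5,6-epoxy-1-hydroxy-4-(4-methoxybenzyloxy)cyclohex-2-ene-3-carboxylate (target numbering; epoxide cis to the C4 ether, C1 hydroxyl trans to the epoxide) | C1=C(C(=O)OC)[C@@H](OCc3ccc(OC)cc3)[C@H]2O[C@@]2(CC=C)[C@@H]1O
A2 | alternative 1 | methyl 6-allyl-1,6-epoxy-5-hydroxy-4-(4-methoxybenzyloxy)cyclohex-2-ene-3-carboxylate (target numbering; C5 hydroxyl cis to the C4 ether, epoxide on the opposite face) | C1=C(C(=O)OC)[C@@H](OCc3ccc(OC)cc3)[C@@H](O)[C@]2(CC=C)O[C@@H]21
A3 | alternative 2 | methyl (2E)-4-[5-(tert-butyldimethylsilyloxy)-4-(tert-butyldimethylsilyloxymethyl)-3-ethenyl-2-hydroxy-7-oxabicyclo[4.1.0]hept-3-en-1-yl]-2-methylbut-2-enoate (silyloxy group cis and hydroxyl trans to the epoxide) | C=CC1=C(CO[Si](C)(C)C(C)(C)C)[C@@H](O[Si](C)(C)C(C)(C)C)[C@H]2O[C@@]2(C/C=C(\C)C(=O)OC)[C@@H]1O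
A4 | alternative 2 | open-chain epoxy enyne: methyl (2E)-4-{3-[1-(tert-butyldimethylsilyloxy)-2-(tert-butyldimethylsilyloxymethyl)prop-2-enyl]-2-(1-hydroxyprop-2-ynyl)oxiran-2-yl}-2-methylbut-2-enoate (configuration as in A3) | C#C[C@@H](O)[C@]1(C/C=C(\C)C(=O)OC)O[C@@H]1[C@H](O[Si](C)(C)C(C)(C)C)C(=C)CO[Si](C)(C)C(C)(C)C
A5 | alternative 3 | methyl (2E)-4-{4-(tert-butyldimethylsilyloxymethyl)-3-[(E)-hept-1-enyl]-2-hydroxy-5-methoxyphenyl}-2-methylbut-2-enoate | Oc1c(/C=C/CCCCC)c(CO[Si](C)(C)C(C)(C)C)c(OC)cc1C/C=C(\C)C(=O)OC
A6 | alternative 3 | pentacarbonyl{1-methoxy-2-(tert-butyldimethylsilyloxymethyl)deca-2,4-dienylidene}chromium ((4E); geometry of the 2,3-alkene immaterial) | COC(=[Cr](=C=O)(=C=O)(=C=O)(=C=O)=C=O)C(CO[Si](C)(C)C(C)(C)C)=C/C=C/CCCCC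
A7 | alternative 3 | methyl (2E)-2-methylhex-2-en-5-ynoate | C#CC/C=C(\C)C(=O)OC
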